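Feature used: in the 3,4-dihydroisocoumarin ring the lactone carbonyl C1 sits on C8a and the benzylic C4 on the adjacent C4a. This is the carbon pattern of a homophthalic acid, and the remaining ring atoms C3 (with its methyl group) and O2 are the C=O of acetaldehyde.
Target ⇐ (BCl3) tri-O-isopropyl ether ⇐ (radical loss of a C4-CO2H) 1-oxoisochroman-4-carboxylic acid ⇐ (C3–C4 and O2–C1) hexasubstituted homophthalic anhydride + acetaldehyde under a cinchona squaramide.
Anhydride ⇐ diacid ⇐ dibenzyl ester. The acids travel as benzyl esters and the phenols as isopropyl ethers, because the 2-methylchromone would not survive saponification of a 2,6-disubstituted benzoate, whereas hydrogenolysis is neutral.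
CH2 bridge ⇐ Negishi coupling of a bromohomophthalate with a chromon-6-ylmethylzinc chloride. The bromide comes from 2,4-dihydroxy-3,6-dimethylbenzoic acid, which already holds the arene pattern (lateral carboxylation of its 6-methyl group gives C4 and the traceless carboxyl); the zinc reagent comes from eugenin, with C6 addressed through its 5-OH.
Ring order: the arene and chromone rings are bought; the anhydride ring is closed in step 11 and exchanged for the lactone ring in step 12.

Key step: step 12

Assumption: the quinidine-derived squaramide is taken to deliver the enolate to the Si face of acetaldehyde (which gives 3R), by analogy with the sense this catalyst family shows with other aldehydes; the sense is verified on the first batch, and the quinine-derived pseudo-enantiomer is used if it is the reverse.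

Step 1
Reactants: 1 2,4-dihydroxy-3,6-dimethylbenzoic acid
Product: 2 benzyl 2,4-dihydroxy-3,6-dimethylbenzoate
Conditions: BnBr (1.05 equiv), KHCO3, DMF, rt
Reagents that add atoms: benzyl bromide, BrCc1ccccc1
Why: Carboxylate O-alkylation (SN2) under bicarbonate, which ionises only the CO2H and leaves both phenols free, at a temperature at which the β-resorcylic acid does not decarboxylate; the benzyl ester is chosen because it later leaves by O–CH2 cleavage.

Step 2
Reactants: 2 benzyl 2,4-dihydroxy-3,6-dimethylbenzoate
Product: 3 benzyl 3,6-dimethyl-2,4-di(propan-2-yloxy)benzoate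
Conditions: 2-bromopropane (excess), K2CO3, DMF, 70 °C, sealed vessel
Reagents that add atoms: 2-bromopropane, CC(C)Br
Why: Williamson ether synthesis on both phenoxides (the ester-chelated 2-OH needs the heat and the excess halide); isopropyl ethers stand LDA, Pd(0), H2/Pd and radical conditions and are later cleaved by BCl3 without loss of an aryl methyl ether.

Step 3
Reactants: 3 benzyl 3,6-dimethyl-2,4-di(propan-2-yloxy)benzoate
Product: 4 benzyl 3-bromo-2,5-dimethyl-4,6-di(propan-2-yloxy)benzoate
Conditions: NBS (1.05 equiv), MeCN, 0 °C to rt, dark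
Reagents that add atoms: N-bromosuccinimide, O=C1CCC(=O)N1Br
Why: Electrophilic aromatic bromination at the only unsubstituted ring carbon, which is ortho to one alkoxy group and para to the other; polar solvent and darkness suppress benzylic radical bromination.

Step 4
Reactants: 4 benzyl 3-bromo-2,5-dimethyl-4,6-di(propan-2-yloxy)benzoate
Product: 5 benzyl 2-[2-(benzyloxy)-2-oxoethyl]-3-bromo-5-methyl-4,6-di(propan-2-yloxy)benzoate
Conditions: LDA (2.3 equiv), THF, −78 °C; (BnO)2CO, −78 to −30 °C; AcOH quench
Reagents that add atoms: dibenzyl carbonate, O=C(OCc1ccccc1)OCc1ccccc1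
Why: Lateral lithiation of an o-toluate followed by Claisen-type C-acylation with a carbonate: only the methyl group ortho to the ester gives the conjugated dienolate, LDA does not exchange the aryl bromide, and the second equivalent of base stores the more acidic product as its enolate, so neither proton transfer nor a second acylation takes place.

Step 5
Reactants: 6 eugenin (5-hydroxy-7-methoxy-2-methyl-4H-chromen-4-one)
Product: 7 5-hydroxy-7-methoxy-2-methyl-4-oxo-4H-chromene-6-carbaldehyde
Conditions: MgCl2 (anhydrous), Et3N, (CH2O)n, MeCN, reflux; 1 M HCl work-up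
Reagents that add atoms: paraformaldehyde (as formaldehyde), C=O
Why: Casnati–Skattebøl ortho-formylation: the magnesium phenoxide of the 5-OH hands coordinated formaldehyde only to an ortho carbon, and since the other ortho carbon is the ring-fusion atom C4a only C6 (not C8) can react, after which a second formaldehyde takes the hydride from the benzylic alkoxide.

Step 6
Reactants: 7 5-hydroxy-7-methoxy-2-methyl-4-oxo-4H-chromene-6-carbaldehyde
Product: 8 7-methoxy-2-methyl-4-oxo-5-(propan-2-yloxy)-4H-chromene-6-carbaldehyde
Conditions: 2-iodopropane, K2CO3, DMF, 55 °C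
Reagents that add atoms: 2-iodopropane, CC(C)I
Why: Williamson ether synthesis on the acidic phenol flanked by two carbonyl groups; the mild carbonate base does not enolise the 2-methyl group enough for condensation with the hindered aldehyde.

Step 7
Reactants: 8 7-methoxy-2-methyl-4-oxo-5-(propan-2-yloxy)-4H-chromene-6-carbaldehyde
Product: 9 6-(hydroxymethyl)-7-methoxy-2-methyl-5-(propan-2-yloxy)-4H-chromen-4-one
Conditions: NaBH4 (0.5 equiv), THF–MeOH, −10 °C, short reaction time
Reagents that add atoms: none
Why: Chemoselective borohydride 1,2-reduction: the aldehyde is far more electrophilic than the vinylogous-ester carbonyl of the chromone, so a limited amount of hydride at low temperature stops at the benzylic alcohol.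

Step 8
Reactants: 9 6-(hydroxymethyl)-7-methoxy-2-methyl-5-(propan-2-yloxy)-4H-chromen-4-one
Product: 10 6-(chloromethyl)-7-methoxy-2-methyl-5-(propan-2-yloxy)-4H-chromen-4-one
Conditions: SOCl2 (1.1 equiv), CH2Cl2, 0 °C; cold aq NaHCO3 wash, used without chromatography
Reagents that add atoms: thionyl chloride, O=S(Cl)Cl
Why: Chlorodehydroxylation via the chlorosulfite (SNi/SN1), fast for a benzylic alcohol with two ortho alkoxy groups; the chloride rather than the bromide is made because it ionises less readily and is less prone to Wurtz coupling in the next step.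

Step 9
Reactants: 10 6-(chloromethyl)-7-methoxy-2-methyl-5-(propan-2-yloxy)-4H-chromen-4-one; 5 benzyl 2-[2-(benzyloxy)-2-oxoethyl]-3-bromo-5-methyl-4,6-di(propan-2-yloxy)benzoate
Product: 12 benzyl 2-[2-(benzyloxy)-2-oxoethyl]-3-{[7-methoxy-2-methyl-4-oxo-5-(propan-2-yloxy)-4H-chromen-6-yl]methyl}-5-methyl-4,6-di(propan-2-yloxy)benzoate, via chromon-6-ylmethylzinc chloride 11 (not isolated)
Conditions: 10, Zn dust, LiCl, THF, 25 °C; then 5, Pd(OAc)2 (3 mol%), SPhos (6 mol%), THF, 25 to 50 °C
Reagents that add atoms: none
Why: Negishi coupling: LiCl-assisted zinc insertion into benzylic chlorides tolerates the chromone carbonyl, Pd/SPhos accepts di-ortho-substituted electron-rich aryl bromides, and the benzyl esters and the arylacetate CH2 are inert to the mild benzylic zinc reagent, so the CH2 bridge is formed at a defined carbon of each ring.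

Step 10
Reactants: 12 the dibenzyl ester of step 9
Product: 13 2-(carboxymethyl)-3-{[7-methoxy-2-methyl-4-oxo-5-(propan-2-yloxy)-4H-chromen-6-yl]methyl}-5-methyl-4,6-di(propan-2-yloxy)benzoic acid
Conditions: H2 (1 atm), 10% Pd/C, EtOAc, rt
Reagents that add atoms: none
Why: Hydrogenolysis of benzyl esters: O–CH2Ph cleavage is indifferent to the crowding at the 2,6-disubstituted benzoate carbonyl and is neutral, which spares the chromone that hot hydroxide would open at C2, while isopropyl ethers, the methyl ether and the diarylmethane are not hydrogenolysed.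

Step 11
Reactants: 13 the homophthalic acid of step 10
Product: 14 5-{[7-methoxy-2-methyl-4-oxo-5-(propan-2-yloxy)-4H-chromen-6-yl]methyl}-7-methyl-6,8-di(propan-2-yloxy)-1H-isochromene-1,3(4H)-dione (homophthalic anhydride)
Conditions: Ac2O, toluene, 80 °C; volatiles removed in vacuo, used directly
Reagents that add atoms: none
Why: Cyclodehydration of a homophthalic acid via the mixed anhydride, the standard entry to isochroman-1,3-diones; without an amine base no C4 acetylation occurs, and all by-products are volatile, so the water-sensitive anhydride needs no chromatography.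

Step 12
Reactants: 14 the homophthalic anhydride of step 11; 15 acetaldehyde
Product: 16 (3R,4S)-5-{[7-methoxy-2-methyl-4-oxo-5-(propan-2-yloxy)-4H-chromen-6-yl]methyl}-3,7-dimethyl-1-oxo-6,8-di(propan-2-yloxy)-3,4-dihydro-1H-isochromene-4-carboxylic acid (trans)
Conditions: 15 (5 equiv, cold MTBE solution, syringe pump), 3-{[3,5-bis(trifluoromethyl)phenyl]amino}-4-{[(9R)-6'-methoxycinchonan-9-yl]amino}cyclobut-3-ene-1,2-dione (10 mol%), dry MTBE–CH2Cl2, −30 °C; cold 1 M HCl wash
Reagents that add atoms: none
Why: Deprotonation of C4–H by the quinuclidine nitrogen gives an ammonium enolate that stays hydrogen-bonded to the catalyst, and the two squaramide N–H bonds activate the carbonyl oxygen of acetaldehyde next to it; the enolate carbon adds to the aldehyde (C3–C4), and the new alkoxide acylates on the aryl-bound carbonyl C1 (O2–C1), which opens the anhydride ring and leaves its aliphatic carbonyl as the free C4 acid. The closest known reaction is the cinchona-squaramide-catalysed aldol–lactonisation (formal cycloaddition) of homophthalic anhydrides with aromatic and aliphatic aldehydes to 1-oxoisochroman-4-carboxylic acids. The lactone ring closes 6-exo-trig on C1, since attack on the aliphatic carbonyl would need a β-lactone and does not compete. C3 is set by the catalyst, which offers the Si face of the bound aldehyde to the enolate (3R), and C4 follows from the relative topicity of the same transition state (trans, 4S expected) but is erased in step 13. The step needs aldehyde-face selectivity and cross- over self-aldol selectivity: C4–H, flanked by the arene and an anhydride carbonyl, is the only carbon acid that a tertiary amine can ionise at −30 °C (neither the chromone 2-methyl group nor acetaldehyde is), slow addition keeps the free aldehyde low, and the isopropyl ethers remove every phenolic O–H that could be acylated or bind the squaramide. A cis isomer is harmless only if it is also 3R, so the C3 purity of both diastereomers is checked on a sample of the methyl esters, and a cis fraction of lower purity is removed before step 13.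

Step 13
Reactants: 16 the trans acid of step 12
Product: 18 (3R)-5-{[7-methoxy-2-methyl-4-oxo-5-(propan-2-yloxy)-4H-chromen-6-yl]methyl}-3,7-dimethyl-6,8-di(propan-2-yloxy)-3,4-dihydro-1H-isochromen-1-one, via Barton ester 17 (not isolated)
Conditions: 1-hydroxypyridine-2(1H)-thione, DCC, THF, 0 °C, dark; then Bu3SnH (3 equiv), tungsten lamp, 0 °C to rt
Reagents that add atoms: none
Why: Barton reductive decarboxylation: the stannyl radical adds to the thiocarbonyl sulfur, N–O cleavage and loss of CO2 give the secondary benzylic C4 radical, which takes hydrogen from the weak Sn–H bond (the S–H bond of an alkanethiol is too strong for a benzylic radical); β-scission of C3–O2 to an aroyloxyl radical is too slow to compete, no C4 anion is formed so E1cB ring opening is avoided, and C3 is not touched.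

Step 14
Reactants: 18 the tri-O-isopropyl ether of step 13
Product: 19 (3R)-6,8-dihydroxy-5-[(5-hydroxy-7-methoxy-2-methyl-4-oxo-4H-chromen-6-yl)methyl]-3,7-dimethyl-3,4-dihydro-1H-isochromen-1-one (CNP0180307.1)
Conditions: BCl3 (1 M in CH2Cl2, 8 equiv), CH2Cl2, −78 to 0 °C; H2O quench
Reagents that add atoms: none
Why: Lewis-acid ether cleavage: BCl3 binds the ether oxygens (helped by chelation to the lactone and chromone carbonyl groups for two of them) and chloride takes the secondary isopropyl group, a cleavage known to be much faster than that of a non-chelated aryl methyl ether, so the 7-methoxy group, the lactone and C3 stay as they are.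

Compound list
1 | 2,4-dihydroxy-3,6-dimethylbenzoic acid | Cc1cc(O)c(C)c(O)c1C(O)=O | starting material
2 | benzyl 2,4-dihydroxy-3,6-dimethylbenzoate | Cc1cc(O)c(C)c(O)c1C(=O)OCc1ccccc1 | intermediate
3 | benzyl 3,6-dimethyl-2,4-di(propan-2-yloxy)benzoate | Cc1cc(OC(C)C)c(C)c(OC(C)C)c1C(=O)OCc1ccccc1 | intermediate
4 | benzyl 3-bromo-2,5-dimethyl-4,6-di(propan-2-yloxy)benzoate | Cc1c(Br)c(OC(C)C)c(C)c(OC(C)C)c1C(=O)OCc1ccccc1 | intermediate
5 | benzyl 2-[2-(benzyloxy)-2-oxoethyl]-3-bromo-5-methyl-4,6-di(propan-2-yloxy)benzoate | O=C(Cc1c(Br)c(OC(C)C)c(C)c(OC(C)C)c1C(=O)OCc1ccccc1)OCc1ccccc1 | intermediate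
6 | eugenin | COc1cc(O)c2c(c1)oc(C)cc2=O | starting material
7 | 5-hydroxy-7-methoxy-2-methyl-4-oxo-4H-chromene-6-carbaldehyde | COc1cc2oc(C)cc(=O)c2c(O)c1C=O | intermediate
8 | 7-methoxy-2-methyl-4-oxo-5-(propan-2-yloxy)-4H-chromene-6-carbaldehyde | COc1cc2oc(C)cc(=O)c2c(OC(C)C)c1C=O | intermediate
9 | 6-(hydroxymethyl)-7-methoxy-2-methyl-5-(propan-2-yloxy)-4H-chromen-4-one | COc1cc2oc(C)cc(=O)c2c(OC(C)C)c1CO | intermediate
10 | 6-(chloromethyl)-7-methoxy-2-methyl-5-(propan-2-yloxy)-4H-chromen-4-one | COc1cc2oc(C)cc(=O)c2c(OC(C)C)c1CCl | intermediate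
11 | chromon-6-ylmethylzinc chloride derived from 10 | COc1cc2oc(C)cc(=O)c2c(OC(C)C)c1C[Zn]Cl | intermediate (not isolated)
12 | dibenzyl homophthalate carrying the chromonylmethyl group | COc1cc2oc(C)cc(=O)c2c(OC(C)C)c1Cc1c(OC(C)C)c(C)c(OC(C)C)c(C(=O)OCc2ccccc2)c1CC(=O)OCc1ccccc1 | intermediate
13 | homophthalic acid carrying the chromonylmethyl group | COc1cc2oc(C)cc(=O)c2c(OC(C)C)c1Cc1c(OC(C)C)c(C)c(OC(C)C)c(C(O)=O)c1CC(O)=O | intermediate
14 | homophthalic anhydride, tri-O-isopropyl | COc1cc2oc(C)cc(=O)c2c(OC(C)C)c1Cc1c(OC(C)C)c(C)c(OC(C)C)c2c1CC(=O)OC2=O | intermediate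
15 | acetaldehyde | CC=O | starting material
16 | (3R,4S)-trans-3-methyl-1-oxoisochroman-4-carboxylic acid, tri-O-isopropyl | COc1cc2oc(C)cc(=O)c2c(OC(C)C)c1Cc1c(OC(C)C)c(C)c(OC(C)C)c2c1[C@H](C(O)=O)[C@@H](C)OC2=O | intermediate
17 | Barton ester (2-thioxopyridin-1(2H)-yl ester) of 16 | COc1cc2oc(C)cc(=O)c2c(OC(C)C)c1Cc1c(OC(C)C)c(C)c(OC(C)C)c2c1[C@H](C(=O)ON1C=CC=CC1=S)[C@@H](C)OC2=O | intermediate (not isolated)
18 | (3R)-tri-O-isopropyl ether of the target | COc1cc2oc(C)cc(=O)c2c(OC(C)C)c1Cc1c(OC(C)C)c(C)c(OC(C)C)c2c1C[C@@H](C)OC2=O | intermediate
19 | CNP0180307.1 | COc1cc2oc(C)cc(=O)c2c(O)c1Cc1c(O)c(C)c(O)c2c1C[C@@H](C)OC2=O | target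

Total step count: 14. Longest linear sequence: 10 steps (1–4 then 9–14; the eugenin branch, 5–8 then 9–14, is equally long).

Steps most likely to fail

Step 12. The chromonylmethyl group at C5 crowds the reacting C4, and the two alkoxy donors conjugated with C1 slow the acyl transfer. Retro-aldol, self-condensation of acetaldehyde and weak discrimination of the aldehyde faces may therefore gain weight.
The fallback takes C3 from the chiral pool. It sets out from 4 (with 10 as the source of 11) and comes back at 18.
- The toluate anion of 4 (LDA, THF, −78 to 0 °C) opens (R)-propylene oxide at its CH2 terminus. This gives benzyl 3-bromo-2-[(2R)-2-hydroxypropyl]-5-methyl-4,6-di(propan-2-yloxy)benzoate F1.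
- The alkoxide of F1 (cat. NaH, THF) closes onto the benzyl ester. This gives (3R)-5-bromo-3,7-dimethyl-6,8-di(propan-2-yloxy)-3,4-dihydro-1H-isochromen-1-one F2.
- Negishi coupling of F2 with 11 under the conditions of step 9 gives 18. No bond at the stereocentre is touched on the way.

Step 13. The C4 radical is benzylic and hindered, so hydrogen transfer is slow. The radical may then be captured at the sulfur of unreacted thiohydroxamate or may dimerise. In addition, the activated ester has an acidic C4–H with an aroyloxy group in the β-position, so traces of base may cause eliminative ring opening.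
The fallback replaces the thiohydroxamate chain by reductive single-electron fragmentation of an isolable redox-active ester. It sets out from 16 and comes back at 18.
- N-Hydroxyphthalimide and DIC in CH2Cl2 give the 1,3-dioxoisoindolin-2-yl ester of 16 F3, which can be purified.
- Irradiation with blue light in the presence of Hantzsch ester and catalytic Ru(bpy)3(PF6)2 in THF, without added base, releases the same C4 radical. No thiocarbonyl trap is present, and the oxidised Hantzsch ester acts as hydrogen donor to give 18.

Step 5. The 5-O–Mg unit is tied up in a chelate with the C4 carbonyl. This may lower the reactivity so far that the hydroxymethyl stage condenses with a second chromone to methylene-bridged dimers before it is oxidised.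
The fallback uses halogenation and cross-coupling. It sets out from 6 and comes back at 9.
- Iodination of the free 5-hydroxy compound (NIS, DMF, rt) is known for 5-hydroxy-7-alkoxybenzopyran-4-ones to go ortho to the chelated hydroxyl. It gives 5-hydroxy-6-iodo-7-methoxy-2-methyl-4H-chromen-4-one F4, and the site is confirmed before going on.
- 2-Iodopropane and K2CO3 in DMF give 6-iodo-7-methoxy-2-methyl-5-(propan-2-yloxy)-4H-chromen-4-one F5.
- Stille hydroxymethylation of F5 with (tributylstannyl)methanol (Pd(PPh3)4, dioxane, 100 °C) gives 9.

Further compounds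
F1 | step 12 | benzyl 3-bromo-2-[(2R)-2-hydroxypropyl]-5-methyl-4,6-di(propan-2-yloxy)benzoate | C[C@@H](O)Cc1c(Br)c(OC(C)C)c(C)c(OC(C)C)c1C(=O)OCc1ccccc1
F2 | step 12 | (3R)-5-bromo-3,7-dimethyl-6,8-di(propan-2-yloxy)-3,4-dihydro-1H-isochromen-1-one | Brc1c(OC(C)C)c(C)c(OC(C)C)c2c1C[C@@H](C)OC2=O
F3 | step 13 | 1,3-dioxoisoindolin-2-yl ester of 16 | COc1cc2oc(C)cc(=O)c2c(OC(C)C)c1Cc1c(OC(C)C)c(C)c(OC(C)C)c2c1[C@H](C(=O)ON1C(=O)c3ccccc3C1=O)[C@@H](C)OC2=O
F4 | step 5 | 5-hydroxy-6-iodo-7-methoxy-2-methyl-4H-chromen-4-one | COc1cc2oc(C)cc(=O)c2c(O)c1I
F5 | step 5 | 6-iodo-7-methoxy-2-methyl-5-(propan-2-yloxy)-4H-chromen-4-one | COc1cc2oc(C)cc(=O)c2c(OC(C)C)c1I
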